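Assumption: the target has no stereocentre (it is achiral), so no stereocontrol is needed and the SMILES carry no stereo descriptors.

**Retrosynthetic overview**
1. Target 10 ⇒ 2 × aspidinol 7 + formaldehyde 8. The methylene bridge is made last, at C5, the only free ring position of 7.
2. Aspidinol 7 ⇒ hydroxy ketone 4 by disconnecting the aryl C6–O bond. This is the key step: the last phenolic oxygen is installed by ketone-directed C–H oxygenation.
3. Hydroxy ketone 4 ⇒ 2,6-dimethoxytoluene 1 + butanoyl chloride 2 (Friedel–Crafts acylation with chelation-controlled loss of the ortho O-methyl group).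
4. No ring is formed; the benzene ring is bought. Order of events: acylation/demethylation → C–H oxygenation → dimerisation.

**Step 1**
Reactants: 1 2,6-dimethoxytoluene (1,3-dimethoxy-2-methylbenzene); 2 butanoyl chloride
Product: 4 1-(2-hydroxy-4-methoxy-3-methylphenyl)butan-1-one, via dimethoxy ketone 3 (not isolated)
Conditions: AlCl3 (2.5 equiv), CH2Cl2, 0 °C → reflux; then ice/aq. HCl
Reagents that add atoms: none
Why: Friedel–Crafts acylation can only occur at C3/C5 of 1 (equivalent; ortho to one OMe and para to the other), and excess AlCl3 then removes the crowded O-methyl group lying between the carbonyl and the ring methyl (chelation-controlled ortho-demethylation) while the para OMe survives.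

**Step 2**
Reactants: 4 1-(2-hydroxy-4-methoxy-3-methylphenyl)butan-1-one
Product: 7 aspidinol (1-(2,6-dihydroxy-4-methoxy-3-methylphenyl)butan-1-one), via mono(trifluoroacetate) 5 (not isolated), via bis(trifluoroacetate) 6 (not isolated)
Conditions: (CF3CO)2O/CF3CO2H 1:4, rt, 30 min; then Pd(OCOCF3)2 (10 mol %), K2S2O8 (2 equiv), 50 °C; then H2O–THF, rt
Reagents that add atoms: trifluoroacetic anhydride, O=C(OC(=O)C(F)(F)F)C(F)(F)F (trifluoroacetyl groups of 5 and 6); trifluoroacetic acid, OC(=O)C(F)(F)F (the new aryl oxygen at C6)
Why: Proposed new method: a ketone-directed Pd(II)/Pd(IV) ortho-C–H oxygenation carried out as a second ortho-oxygenation on an electron-rich o-hydroxyaryl ketone masked in situ as its trifluoroacetate; masking stops O,O-chelation of Pd by the hydroxy ketone and phenol oxidation and frees the C=O to bind Pd syn to C6–H, the only ortho C–H, so carboxylate-assisted cyclopalladation can occur only there; persulfate then oxidises Pd(II) to Pd(IV) and C–OCOCF3 reductive elimination gives 6, whose two ester groups protect the phloroglucinol-type ring from over-oxidation until hydrolysis; the para-OMe and meta-Me donors raise carbonyl basicity and ring reactivity to offset the deactivating, twisting o-OCOCF3 group; the closest known reaction type is Pd(II)- or Ru(II)-catalysed ketone-directed ortho-C–H hydroxylation of simple aryl ketones in TFA/TFAA with K2S2O8 or PhI(OCOCF3)2, which is not established next to an o-acyloxy group or for building an acylphloroglucinol.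

**Step 3**
Reactants: 7 aspidinol (2 equiv); 8 formaldehyde
Product: 10 methylenebis(aspidinol) [bis(3-butanoyl-2,4-dihydroxy-6-methoxy-5-methylphenyl)methane], via hydroxymethylaspidinol 9 (not isolated)
Conditions: 37% aq. HCHO (0.5 equiv), NaOH (10 mol %), MeOH–H2O, 0 °C → rt; then dil. HCl
Reagents that add atoms: none
Why: Base-catalysed phenol–formaldehyde condensation (Lederer–Manasse hydroxymethylation, then diarylmethane formation): 7 is hydroxymethylated at C5, its only free ring position, and 9 alkylates C5 of a second molecule of 7, so only the symmetrical dimer can form and no stereocentre arises.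

**Compound list**
1 | 2,6-dimethoxytoluene (1,3-dimethoxy-2-methylbenzene) | COc1cccc(OC)c1C | starting material
2 | butanoyl chloride | CCCC(=O)Cl | starting material
3 | 1-(2,4-dimethoxy-3-methylphenyl)butan-1-one | CCCC(=O)c1ccc(OC)c(C)c1OC | intermediate
4 | 1-(2-hydroxy-4-methoxy-3-methylphenyl)butan-1-one | CCCC(=O)c1ccc(OC)c(C)c1O | intermediate
5 | 6-butanoyl-3-methoxy-2-methylphenyl trifluoroacetate | CCCC(=O)c1ccc(OC)c(C)c1OC(=O)C(F)(F)F | intermediate
6 | 2-butanoyl-5-methoxy-4-methyl-1,3-phenylene bis(trifluoroacetate) | CCCC(=O)c1c(OC(=O)C(F)(F)F)cc(OC)c(C)c1OC(=O)C(F)(F)F | intermediate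
7 | aspidinol, 1-(2,6-dihydroxy-4-methoxy-3-methylphenyl)butan-1-one | CCCC(=O)c1c(O)cc(OC)c(C)c1O | intermediate
8 | formaldehyde | C=O | starting material
9 | 1-[2,6-dihydroxy-3-(hydroxymethyl)-4-methoxy-5-methylphenyl]butan-1-one | CCCC(=O)c1c(O)c(C)c(OC)c(CO)c1O | intermediate
10 | methylenebis(aspidinol), bis(3-butanoyl-2,4-dihydroxy-6-methoxy-5-methylphenyl)methane | CCCC(=O)c1c(O)c(C)c(OC)c(Cc2c(O)c(C(=O)CCC)c(O)c(C)c2OC)c1O | target

**Step count and risks**
Total step count: 3. Longest linear sequence: 3 steps (1 → 4 → 7 → 10).

Steps most likely to fail, most risky first: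

Step 2 (the proposed new method). The o-OCOCF3 group may lower carbonyl basicity and twist the acyl group enough to stop cyclopalladation, and persulfate may attack the anisole ring at C5 or the benzylic methyl. The fallback uses known chemistry, sets out from 1 and comes back at 7, replacing steps 1 and 2. Sterically controlled Ir-catalysed C–H borylation of 1 ([Ir(OMe)(cod)]2, dtbpy, B2pin2, 80 °C) goes to C4, the only C–H not next to a substituent, and gives 2-(3,5-dimethoxy-4-methylphenyl)-4,4,5,5-tetramethyl-1,3,2-dioxaborolane F1. Oxidation in the same flask (Oxone, acetone–water, rt) gives 3,5-dimethoxy-4-methylphenol F2. Acylation of F2 with 2 and AlCl3 (CH2Cl2, 0 °C → rt; the two free positions are equivalent and ortho to OH) gives 1-(6-hydroxy-2,4-dimethoxy-3-methylphenyl)butan-1-one F3. Continued heating with excess AlCl3 (or BBr3 at low temperature) removes the O-methyl group between the carbonyl and the ring methyl to give 7.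

Step 1. The demethylation may stop short or also touch the para OMe. The fallback sets out from 1 and comes back at 4. Mono-demethylation of 1 (EtSNa, DMF, 140 °C) gives 3-methoxy-2-methylphenol F4. Boron-templated ortho-acylation with butanenitrile (BCl3, AlCl3, 1,2-dichloroethane, 80 °C; Sugasawa-type) acylates exclusively ortho to OH, and the only free ortho position is para to OMe; it gives the ketimine 6-butanimidoyl-3-methoxy-2-methylphenol F5. Hydrolysis (2 M HCl, 80 °C) gives 4.

Step 3. The aqueous base condensation may give low conversion or side products from excess formaldehyde. The fallback sets out from 7 and comes back at 10. Mannich reaction of 7 (aq. Me2NH, aq. HCHO, EtOH, rt) gives the isolable Mannich base 1-{3-[(dimethylamino)methyl]-2,6-dihydroxy-4-methoxy-5-methylphenyl}butan-1-one F6. Heating F6 with one further equivalent of 7 (dioxane, reflux) transfers the benzyl unit to C5 of 7 with loss of dimethylamine and gives 10 under base-free conditions.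

**Further compounds**
F1 | step 2 | 2-(3,5-dimethoxy-4-methylphenyl)-4,4,5,5-tetramethyl-1,3,2-dioxaborolane | COc1cc(B2OC(C)(C)C(C)(C)O2)cc(OC)c1C
F2 | step 2 | 3,5-dimethoxy-4-methylphenol | COc1cc(O)cc(OC)c1C
F3 | step 2 | 1-(6-hydroxy-2,4-dimethoxy-3-methylphenyl)butan-1-one | CCCC(=O)c1c(O)cc(OC)c(C)c1OC
F4 | step 1 | 3-methoxy-2-methylphenol | COc1cccc(O)c1C
F5 | step 1 | 6-butanimidoyl-3-methoxy-2-methylphenol | CCCC(=N)c1ccc(OC)c(C)c1O
F6 | step 3 | 1-{3-[(dimethylamino)methyl]-2,6-dihydroxy-4-methoxy-5-methylphenyl}butan-1-one | CCCC(=O)c1c(O)c(C)c(OC)c(CN(C)C)c1O
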